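One mole per litre of L, rather than one minute, is the unit in which the loss of G is best counted in these flasks.

| flask | L | G | remark | time |
|---|---|---|---|---|
| amber | 0.40 M | 3.1 mM (in portions, 3) | run made earlier; portions every 40 s |  |
| green | 0.40 M | 55 mM (in portions, 3) | run made earlier; portions every 40 s |  |
| ochre | 0.74 M | 10 mM (in portions, 3) | run made earlier; portions every 40 s |  |
| east | 1.5 M | 10 mM (in portions, 3) | the portions of G follow each other after 80 s, the first at the start | 2.0 min |
| north-east | 0.40 M | 10 mM (in portions, 3) | the portions of G follow each other after 40 s, the first at the start | 2.0 min |
| south | 0.40 M | 40 mM (in portions, 3) | the portions of G follow each other after 10 s, the first at the start | 2.0 min |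
| south-west | 0.25 M | 2.5 mM (in portions, 3) | the portions of G follow each other after 40 s, the first at the start | 2.0 min |
| west | 0.80 M | 10 mM (in portions, 3) | the portions of G follow each other after 40 s, the first at the start | 2.0 min |
| south-east | 0.40 M | 20 mM (in portions, 3) | the portions of G follow each other after 40 s, the first at the start | 2.0 min |

| run | time / s | J / % |
|---|---|---|
| amber | 10.0 | 0.4 |
| amber | 20.0 | 0 |
| amber | 40.0 | 0.5 |
| amber | 60.0 | 5.6 |
| amber | 80.0 | 9.8 |
| green | 10.0 | 4.3 |
| green | 12.0 | 5.5 |
| green | 25.0 | 10.4 |
| green | 40.0 | 14.3 |
| green | 80.0 | 80.3 |
| ochre | 10.0 | 0.8 |
| ochre | 20.0 | 0.4 |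
| ochre | 40.0 | 1.0 |
| ochre | 60.0 | 13.3 |
| ochre | 80.0 | 23.3 |

(each reading ± 0.5 percentage points)

- what was read earlier has a scatter of 0.5 percentage points, one standard deviation
- candidate steps: G + Q -> G + J; L + G -> X; L -> Q; L <-> Z
- percentages count the whole charge, also what has not yet gone in

- ranking by amount of J, in percent of the L charged, from high to low, at 2.0 min (east / north-east / south / south-west / west / south-east)
- the amount of J, in percent of the L charged of the flask you put first, at 2.0 min
- the amount of J, in percent of the L charged of the flask you put last, at 2.0 min

How much does G work once L has largely gone? In the green run, everything not yet J is treated as Q and its loss as pseudo-first-order. That gives 0.00303 /s before the second portion and 0.0368 /s after it. If the second portion counts as intact, the first keeps a share of 8.25%, as a reading.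

Does that loss depend on time? L + G → X and L → Q both run in proportion to c(L), so dividing one rate by the other removes time: ln c(G) falls by a fixed amount per unit of c(L) that disappears. That amount, read from the green run as 6.24 /M, is the toll; any Z counts as L still to come.

What does the toll do to a first portion? It keeps exp(−toll × c(L)): 8.25% in north-east, 0.681% in west and 21.0% in south-west. North-east and west therefore run mainly on later portions and should lie close together. East's third portion falls at 160 s, later than 120 s, so two portions go in there; the first keeps 0.00866% by this reckoning, so east should run on its second portion, added at 80 s.

The forecast, holding that “G added early therefore dies”, gives south > south-east > north-east > west > east > south-west, with 95% for the first flask and 23% for the last.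

The flasks give south > south-east > north-east > west > east > south-west, with 89.2% in south and 23.8% in south-west, so "top" lies 5.8 percentage points below the forecast.

    G + Q → G + J (k = 2.50 /M/s)
    L + G → X (k = 0.700 /M/s)
    L → Q (k = 0.0950 /s)
    L ⇌ Z (K = 0.370, k = 0.210 /s)

In south, the half-life of L by L → Q alone, 7.30 s, is shorter than the interval of 10 s, and at 0.333 min the last portion meets L 16.2% and Z 6.87%. The toll turns G 21.1% plus that portion into 30.6% of G at the end; south holds 29.6%.

With 0.62 M of L instead of 0.25 M, the neighbour of south-west keeps 2.09% of its first portion, which puts 32.6% of the G charged into X from that portion. That neighbour holds X 42.2% and J 19.4%, against 32.0% and 23.8% in south-west.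

Readings and results are simulated with made-up constants, noise included.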